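The target is cut at C8, the carbon that holds the ether oxygen O4' of ring B, the future hydroxymethyl carbon C9 and the benzylic carbinol C7 on ring A. One rhodium-carbene three-component coupling unites phenol 3, aldehyde 5 and ethyl diazoacetate 6 into ester 8. It makes the C8–O4' and C7–C8 bonds and sets both stereocentres in the threo sense (7R,8R in the target), with no ring formed. The precursors are simple: 3 is a 2,6-dimethoxyphenol whose para side chain is held as a methyl ester, and 5 is a benzaldehyde with acetoxy para and methoxy groups meta to the formyl group. A single hydride reduction then unmasks triol 9.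

Key step: step 3

Assumption: a short screen is taken to identify which antipode of the chiral phosphoric acid gives the required sense; (R)-TRIP, (R)-3,3'-bis(2,4,6-triisopropylphenyl)-1,1'-binaphthyl-2,2'-diyl hydrogen phosphate, is written. The ester-bearing carbon is 2S in 8 and 8R in 9 with no change in space, because CO2Et outranks the carbinol carbon whereas CH2OH does not.

Step 1
Reactants: 1 sinapic acid
Product: 3 methyl 3-(4-hydroxy-3,5-dimethoxyphenyl)propanoate, via dihydrosinapic acid 2 (not isolated)
Conditions: H2 (1 atm), 10% Pd/C, MeOH, rt; filter through Celite; then H2SO4 (cat.), reflux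
Reagents that add atoms: methanol, CO
Why: Hydrogenation of the cinnamate C=C bond over palladium leaves the arene, the phenol and the aryl ethers untouched, and Fischer esterification of the saturated acid in the same methanol solution is driven by the solvent excess, so that the phenol becomes the only O–H group of the ring B partner and no stereocentre is involved.

Step 2
Reactants: 4 syringaldehyde
Product: 5 4-formyl-2,6-dimethoxyphenyl acetate
Conditions: Ac2O, pyridine, DMAP (cat.), CH2Cl2, 0 °C to rt
Reagents that add atoms: acetic anhydride, CC(=O)OC(C)=O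
Why: Nucleophile-catalysed O-acylation of the phenol is fast under basic conditions that leave the formyl group alone, and the acetate both shields the ring A phenol from the carbene and makes the aldehyde more electrophilic.

Step 3
Reactants: 3 methyl 3-(4-hydroxy-3,5-dimethoxyphenyl)propanoate; 5 4-formyl-2,6-dimethoxyphenyl acetate; 6 ethyl diazoacetate
Product: 8 ethyl (2S,3R)-3-(4-acetoxy-3,5-dimethoxyphenyl)-2-[2,6-dimethoxy-4-(3-methoxy-3-oxopropyl)phenoxy]-3-hydroxypropanoate, via aryloxy enol 7 (not isolated)
Conditions: Rh2(OAc)4 (2 mol%), (R)-TRIP (10 mol%), 4 Å MS, CH2Cl2, −20 °C; 6 (1.3 equiv) added over 2 h to 3 (1.2 equiv) and 5 (1.0 equiv)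
Reagents that add atoms: none
Why: Proposed new method: Rh2(OAc)4 converts 6 into an electrophilic rhodium carbene, the phenol oxygen of 3 adds to it, and the oxonium ylide so formed (equivalent to its metal-associated enol tautomer 7) is captured at carbon by aldehyde 5 inside a hydrogen-bonded complex with the chiral phosphoric acid before the 1,2-proton shift can release the simple O–H insertion ether. The closest known reaction type is the three-component coupling of diazo esters, alcohols and aldehydes or imines under Rh2(OAc)4 and a chiral acid co-catalyst through trapped oxonium ylides, which is established for aryl diazoacetates and aliphatic alcohols but not for a phenol combined with an unsubstituted diazoacetate. No ring is closed; the new bonds are C8–O4' and C7–C8. Both stereocentres (C2 of 8 = C8, S; C3 of 8 = C7, R) arise in the C–C bond formation and are controlled by the phosphate, whose P=O accepts the enol O–H while its P–OH activates the formyl oxygen, so that one enol face meets one aldehyde face and the threo relationship follows from the same organised transition state. The step needs oxygen-over-carbon chemoselectivity and trapping faster than proton transfer: in 3 the two positions ortho and the position para to the hydroxyl are substituted, which leaves O–H attack as the only fast channel, and in 5 the acetoxy group para and the two methoxy groups meta to CHO make the carbonyl electrophilic enough to intercept 7. Slow addition of 6 and a slight excess of 3 keep carbene dimerisation and insertion into the new C7–OH of 8 in check.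

Step 4
Reactants: 8 ethyl (2S,3R)-3-(4-acetoxy-3,5-dimethoxyphenyl)-2-[2,6-dimethoxy-4-(3-methoxy-3-oxopropyl)phenoxy]-3-hydroxypropanoate
Product: 9 (1R,2R)-1-(4-hydroxy-3,5-dimethoxyphenyl)-2-[4-(3-hydroxypropyl)-2,6-dimethoxyphenoxy]propane-1,3-diol
Conditions: LiAlH4 (5 equiv), THF, 0 °C to rt; aq. potassium sodium tartrate work-up
Reagents that add atoms: none
Why: Hydride reduction with LiAlH4 should turn both carboxylic esters into primary alcohols and cleave the aryl acetate to the phenol in one operation, as is routine for α-aryloxy-β-hydroxy esters, while C7 and C8 keep their configuration because ester reduction at 0 °C outruns retro-aldol cleavage of the C7 alkoxide and the neutral tartrate work-up avoids acid-induced ionisation at the p-hydroxybenzylic C7.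

Compound list
1 | sinapic acid [(E)-3-(4-hydroxy-3,5-dimethoxyphenyl)prop-2-enoic acid] | COc1cc(/C=C/C(=O)O)cc(OC)c1O | starting material
2 | dihydrosinapic acid [3-(4-hydroxy-3,5-dimethoxyphenyl)propanoic acid] | COc1cc(CCC(=O)O)cc(OC)c1O | intermediate
3 | methyl 3-(4-hydroxy-3,5-dimethoxyphenyl)propanoate | COC(=O)CCc1cc(OC)c(O)c(OC)c1 | intermediate
4 | syringaldehyde [4-hydroxy-3,5-dimethoxybenzaldehyde] | COc1cc(C=O)cc(OC)c1O | starting material
5 | 4-formyl-2,6-dimethoxyphenyl acetate | COc1cc(C=O)cc(OC)c1OC(C)=O | intermediate
6 | ethyl diazoacetate | CCOC(=O)C=[N+]=[N-] | starting material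
7 | aryloxy enol 1-ethoxy-2-[2,6-dimethoxy-4-(3-methoxy-3-oxopropyl)phenoxy]ethen-1-ol [enol tautomer of the oxonium ylide formed from 3 and the rhodium carbene of 6; double-bond geometry not defined] | CCOC(O)=COc1c(OC)cc(CCC(=O)OC)cc1OC | intermediate
8 | ethyl (2S,3R)-3-(4-acetoxy-3,5-dimethoxyphenyl)-2-[2,6-dimethoxy-4-(3-methoxy-3-oxopropyl)phenoxy]-3-hydroxypropanoate | COc1cc([C@@H](O)[C@@H](C(=O)OCC)Oc2c(OC)cc(CCC(=O)OC)cc2OC)cc(OC)c1OC(C)=O | intermediate
9 | (1R,2R)-1-(4-hydroxy-3,5-dimethoxyphenyl)-2-[4-(3-hydroxypropyl)-2,6-dimethoxyphenoxy]propane-1,3-diol (threo, 7R,8R) | COc1cc([C@@H](O)[C@@H](CO)Oc2c(OC)cc(CCCO)cc2OC)cc(OC)c1O | target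

Total step count: 4. Longest linear sequence: 3 steps (steps 1, 3 and 4 from sinapic acid; the branch through steps 2, 3 and 4 from syringaldehyde is equally long).

Steps most likely to fail

1. Step 3. Proton transfer within the oxonium ylide may outrun capture by the aldehyde, so that only O–H insertion occurs, or capture may proceed with poor facial and threo/erythro control. The fallback uses known chemistry, sets out from 5, 6 and 3 and comes back to the route at 8. Aldehyde 5 is homologated with 6 under SnCl2 catalysis (Roskamp reaction, CH2Cl2, rt) to ethyl 3-(4-acetoxy-3,5-dimethoxyphenyl)-3-oxopropanoate F1. Regitz diazo transfer (4-acetamidobenzenesulfonyl azide, Et3N, MeCN) should then give ethyl 3-(4-acetoxy-3,5-dimethoxyphenyl)-2-diazo-3-oxopropanoate F2. Rh2(OAc)4-catalysed O–H insertion of phenol 3 (toluene, 60 °C) should give racemic, configurationally labile ethyl 3-(4-acetoxy-3,5-dimethoxyphenyl)-2-[2,6-dimethoxy-4-(3-methoxy-3-oxopropyl)phenoxy]-3-oxopropanoate F3. Asymmetric transfer hydrogenation with dynamic kinetic resolution (RuCl[(S,S)-TsDPEN](p-cymene), HCO2H/Et3N 5:2, CH2Cl2, 30 °C) reduces the ketone while C2 equilibrates through the enol. This reaction type is known to give syn α-alkoxy-β-hydroxy esters, and the syn isomer is the threo ester 8. The (S,S) catalyst is expected to give 3R by analogy with aryl ketones, and the antipode is used if the sense proves opposite.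

2. Step 4. The metal alkoxide at C7 may fragment by retro-aldol cleavage, or C8 may equilibrate, before the neighbouring ester is reduced; the polar phenolic triol may also be held back by aluminium salts. The fallback sets out from 8 and comes back to the route at 9. Silylation of the C7 hydroxyl (TBSOTf, 2,6-lutidine, CH2Cl2, 0 °C) gives ethyl (2S,3R)-3-(4-acetoxy-3,5-dimethoxyphenyl)-3-[(tert-butyldimethylsilyl)oxy]-2-[2,6-dimethoxy-4-(3-methoxy-3-oxopropyl)phenoxy]propanoate F4, in which no alkoxide can form next to the ester. LiAlH4 (THF, 0 °C) then reduces both esters and cleaves the acetate to give (2R,3R)-3-[(tert-butyldimethylsilyl)oxy]-3-(4-hydroxy-3,5-dimethoxyphenyl)-2-[4-(3-hydroxypropyl)-2,6-dimethoxyphenoxy]propan-1-ol F5. Buffered fluoride (Bu4NF, AcOH, THF, 0 °C to rt) removes the silyl group and should return 9.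

3. Step 1. Esterification may stop short, so that free acid 2 is carried into step 3, where a carboxylic acid would itself consume the carbene by O–H insertion. The fallback sets out from 4 and comes back to the route at 3. Wittig olefination of syringaldehyde 4 with methyl (triphenylphosphoranylidene)acetate (toluene, 90 °C) gives methyl (E)-3-(4-hydroxy-3,5-dimethoxyphenyl)prop-2-enoate F6, so that the ester arrives with the carbon chain and no free acid ever appears. Hydrogenation (H2, 10% Pd/C, EtOAc, rt) should then give 3.

Further compounds
F1 | step 3 | ethyl 3-(4-acetoxy-3,5-dimethoxyphenyl)-3-oxopropanoate | CCOC(=O)CC(=O)c1cc(OC)c(OC(C)=O)c(OC)c1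
F2 | step 3 | ethyl 3-(4-acetoxy-3,5-dimethoxyphenyl)-2-diazo-3-oxopropanoate | CCOC(=O)C(=[N+]=[N-])C(=O)c1cc(OC)c(OC(C)=O)c(OC)c1
F3 | step 3 | ethyl 3-(4-acetoxy-3,5-dimethoxyphenyl)-2-[2,6-dimethoxy-4-(3-methoxy-3-oxopropyl)phenoxy]-3-oxopropanoate (racemic) | CCOC(=O)C(Oc1c(OC)cc(CCC(=O)OC)cc1OC)C(=O)c1cc(OC)c(OC(C)=O)c(OC)c1
F4 | step 4 | ethyl (2S,3R)-3-(4-acetoxy-3,5-dimethoxyphenyl)-3-[(tert-butyldimethylsilyl)oxy]-2-[2,6-dimethoxy-4-(3-methoxy-3-oxopropyl)phenoxy]propanoate | COc1cc([C@@H](O[Si](C)(C)C(C)(C)C)[C@@H](C(=O)OCC)Oc2c(OC)cc(CCC(=O)OC)cc2OC)cc(OC)c1OC(C)=O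
F5 | step 4 | (2R,3R)-3-[(tert-butyldimethylsilyl)oxy]-3-(4-hydroxy-3,5-dimethoxyphenyl)-2-[4-(3-hydroxypropyl)-2,6-dimethoxyphenoxy]propan-1-ol | COc1cc([C@@H](O[Si](C)(C)C(C)(C)C)[C@@H](CO)Oc2c(OC)cc(CCCO)cc2OC)cc(OC)c1O
F6 | step 1 | methyl (E)-3-(4-hydroxy-3,5-dimethoxyphenyl)prop-2-enoate | COC(=O)/C=C/c1cc(OC)c(O)c(OC)c1
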